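The synthesis rests on cutting C3a–C8a and C7–C8 of the hydroazulene (C3 carbinol, C4 acyloxy carbon, C6 formyl-bearing carbon, C8a methyl-bearing carbon). The feature exploited is the C4 oxygen of the seven-membered ring, flanked by C3a and by the C5–C6=C7 unit. C3a–C4–C5–C6–C7 is read as the carbon chain of a 3-oxidopyrylium, with its ring oxygen bridging C3a and C7. One intramolecular (5+2) cycloaddition closes the cyclopentane and the cycloheptenone and sets C3a, C7 and C8a from C3. The precursor is a 6-acetoxypyran-3-one carrying a silylated tertiary carbinol with a 3-methylbut-3-enyl arm. Two electron-transfer cleavages then excise the bridging oxygen.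

Key step: step 12

Remark: hydroazulene numbering is used for all atoms that end in the bicycle. Compounds 13–15 are carried as mixtures of epimers at the carbinol and pyranone carbons, because these centres become planar in 16. Their SMILES leave those centres undefined.

Step 1
Reactants: 1 3-methylbutanal
Product: 2 3-methyl-2-methylidenebutanal
Conditions: 37% aq HCHO, pyrrolidine (10 mol %), EtCO2H (10 mol %), i-PrOH, 45 °C
Reagents that add atoms: formaldehyde, C=O
Why: Amine-catalysed Mannich condensation (α-methylenation of an aldehyde), in which the enamine of 1 adds to formaldehyde and loss of the amine leaves the 2-substituted acrolein without forming a stereocentre.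

Step 2
Reactants: 2 3-methyl-2-methylidenebutanal
Product: 3 3-methyl-2-methylidenebutan-1-ol
Conditions: NaBH4, CeCl3·7H2O, MeOH, 0 °C
Reagents that add atoms: none
Why: Luche 1,2-reduction, in which the cerium-modified borohydride attacks only the carbonyl carbon of the enal and leaves the 1,1-disubstituted alkene untouched.

Step 3
Reactants: 3 3-methyl-2-methylidenebutan-1-ol
Product: 4 (R)-[2-(propan-2-yl)oxiran-2-yl]methanol
Conditions: Ti(Oi-Pr)4 (5 mol %), D-(−)-DIPT (6 mol %), t-BuOOH, 4 Å MS, CH2Cl2, −20 °C
Reagents that add atoms: tert-butyl hydroperoxide, CC(C)(C)OO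
Why: Sharpless asymmetric epoxidation of a 2-substituted allylic alcohol under catalytic conditions with sieves, which limit opening of the 2,2-disubstituted epoxide, and the D-(−)-tartrate complex delivers oxygen to the alkene face that makes the quaternary carbon (future C3) R.

Step 4
Reactants: 4 (R)-[2-(propan-2-yl)oxiran-2-yl]methanol; 5 (2-methylprop-2-en-1-yl)magnesium chloride
Product: 6 (2R)-5-methyl-2-(propan-2-yl)hex-5-ene-1,2-diol
Conditions: 5 (3 equiv), CuI (10 mol %), THF, −30 → 0 °C
Reagents that add atoms: none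
Why: Copper-catalysed SN2 opening of the epoxide at its unsubstituted CH2 by the allylic Grignard reagent (the first equivalent only deprotonates the alcohol), in which the C–O bond at the stereocentre is not touched and the degenerate Payne shift of the alkoxide regenerates the same enantiomer, so C3 is retained.

Step 5
Reactants: 6 (2R)-5-methyl-2-(propan-2-yl)hex-5-ene-1,2-diol
Product: 7 (2R)-5-methyl-2-(propan-2-yl)-1,2-bis(triethylsilyloxy)hex-5-ene
Conditions: TESOTf (2.5 equiv), 2,6-lutidine, CH2Cl2, 0 °C
Reagents that add atoms: triethylsilyl trifluoromethanesulfonate, CC[Si](CC)(CC)OS(=O)(=O)C(F)(F)F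
Why: Silylation with a silyl triflate and a hindered pyridine base, the standard way to cap a crowded tertiary alcohol, and the primary alcohol is silylated along with it.

Step 6
Reactants: 7 (2R)-5-methyl-2-(propan-2-yl)-1,2-bis(triethylsilyloxy)hex-5-ene
Product: 8 (2R)-5-methyl-2-(propan-2-yl)-2-(triethylsilyloxy)hex-5-enal
Conditions: (COCl)2, DMSO, CH2Cl2, −78 → −40 °C; Et3N, −78 °C → rt
Reagents that add atoms: none
Why: Swern oxidation applied directly to a primary triethylsilyl ether, in which the chlorosulfonium salt desilylates and oxidises only the unhindered primary ether while the tertiary ether stays, and the quaternary α-carbon cannot epimerise.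

Step 7
Reactants: 9 methyl 5-bromofuran-3-carboxylate
Product: 10 (5-bromofuran-3-yl)methanol
Conditions: DIBAL-H (2.5 equiv), CH2Cl2, −78 → 0 °C; Rochelle salt work-up
Reagents that add atoms: none
Why: Ester reduction with DIBAL-H, which at low temperature leaves the furyl C–Br bond intact.

Step 8
Reactants: 10 (5-bromofuran-3-yl)methanol
Product: 11 [(5-bromofuran-3-yl)methoxy](tert-butyl)diphenylsilane
Conditions: TBDPSCl, imidazole, DMF, rt
Reagents that add atoms: tert-butyl(chloro)diphenylsilane, CC(C)(C)[Si](Cl)(c1ccccc1)c1ccccc1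
Why: Standard silyl ether formation, with TBDPS chosen because it outlasts the later removal of the tertiary TES ether and is a poor leaving group under electron transfer.

Step 9
Reactants: 11 [(5-bromofuran-3-yl)methoxy](tert-butyl)diphenylsilane; 8 (2R)-5-methyl-2-(propan-2-yl)-2-(triethylsilyloxy)hex-5-enal
Product: 13 (2R)-1-[4-(tert-butyldiphenylsilyloxymethyl)furan-2-yl]-5-methyl-2-(propan-2-yl)-2-(triethylsilyloxy)hex-5-en-1-ol (both C1 epimers), via 2-furyllithium 12 (not isolated)
Conditions: n-BuLi (1.05 equiv), THF, −78 °C; 8, −78 °C; AcOH, −78 °C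
Reagents that add atoms: none
Why: Bromine–lithium exchange places the metal on the furan α-carbon remote from the side chain without relying on the regiochemistry of a deprotonation, 1,2-addition to the non-enolisable aldehyde follows, the new carbinol centre is formed without control (harmless, since it is lost in 16), and the cold acidic quench forestalls O-to-O silyl migration.

Step 10
Reactants: 13 (2R)-1-[4-(tert-butyldiphenylsilyloxymethyl)furan-2-yl]-5-methyl-2-(propan-2-yl)-2-(triethylsilyloxy)hex-5-en-1-ol
Product: 14 5-(tert-butyldiphenylsilyloxymethyl)-2-[(3R)-2,6-dimethyl-3-(triethylsilyloxy)hept-6-en-3-yl]-6-hydroxy-2H-pyran-3(6H)-one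
Conditions: NBS (1.0 equiv), NaHCO3, THF–H2O (4:1), 0 °C
Reagents that add atoms: water, O
Why: Achmatowicz rearrangement, in which one equivalent of NBS oxidises the electron-rich furan far faster than the isolated alkene, hydrolysis gives the enedial-type intermediate, the carbinol oxygen closes onto the aldehyde, and the furan 4-substituent ends on pyranone C5 (future C6).

Step 11
Reactants: 14 5-(tert-butyldiphenylsilyloxymethyl)-2-[(3R)-2,6-dimethyl-3-(triethylsilyloxy)hept-6-en-3-yl]-6-hydroxy-2H-pyran-3(6H)-one
Product: 15 5-(tert-butyldiphenylsilyloxymethyl)-6-[(3R)-2,6-dimethyl-3-(triethylsilyloxy)hept-6-en-3-yl]-5-oxo-5,6-dihydro-2H-pyran-2-yl acetate numbered from the acetal carbon (the 6-acetoxy derivative of 14)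
Conditions: Ac2O, pyridine, DMAP (cat.), CH2Cl2, 0 °C
Reagents that add atoms: acetic anhydride, CC(=O)OC(C)=O
Why: DMAP-catalysed acylation of the lactol hydroxyl, kept cold and with a weak base so that the acetate is not ionised prematurely.

Step 12
Reactants: 15 6-acetoxypyranone with the (3R)-2,6-dimethyl-3-(triethylsilyloxy)hept-6-en-3-yl side chain
Product: 17 (3R,3aS,7S,8aR)-6-(tert-butyldiphenylsilyloxymethyl)-8a-methyl-3-(propan-2-yl)-3-(triethylsilyloxy)-1,2,3,7,8,8a-hexahydro-4H-3a,7-epoxyazulen-4-one, via oxidopyrylium ylide 16 (not isolated)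
Conditions: DBU (1.5 equiv), MeCN (0.01 M), rt → 60 °C
Reagents that add atoms: none
Why: DBU removes the proton at C3a of 15 and acetate leaves from C7, which gives the aromatic 3-oxidopyrylium 16; its termini C3a and C7 then add to the same face of the tethered C8a=C8 bond in a single concerted event. The closest known reaction type is the intramolecular oxidopyrylium–alkene (5+2) cycloaddition of 6-acetoxypyranones, documented for three-atom tethers and for 1,1-disubstituted alkenes that leave a quaternary carbon. The cyclopentane (C3a–C3–C2–C1–C8a) closes through the C3a–C8a bond with the tether exo, on the side of the pyrylium oxygen, the only arrangement in which the bridgehead C3a–C3 bond and the C8a–C1 bond reach the small dihedral angle of a fused five-membered ring, and the cycloheptenone (C3a–C4–C5–C6–C7–C8–C8a) closes at the same time through the C7–C8 bond as the seven-carbon perimeter of an 8-oxabicyclo[3.2.1]oct-3-en-2-one. C3a, C7 and C8a are formed together: their mutual relation follows from the suprafacial addition and the exo tether, which turns the 8a-methyl endo and anti to the oxygen bridge, and their relation to C3 follows from the ylide face that the alkene reaches. The step therefore needs regio- and face selectivity: the tether length lets C8a reach only C3a, and in the reacting rotamer C2 points to the alkene, so that of the two other C3 substituents one lies beside the bare ring oxygen and the other beside the C4 oxido group on the same side of the nascent cyclopentane as the endo methyl; the branched isopropyl group should take the open site and the silyl ether oxygen, whose SiEt3 group can turn outward, the crowded one, which puts the 8a-methyl cis to the C3 oxygen. High dilution and the bulky C3 substituent hold back ylide dimerisation, and C3a carries no hydrogen in 17, so the β-silyloxy group cannot be eliminated there.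

Step 13
Reactants: 17 (3R,3aS,7S,8aR)-oxygen-bridged hydroazulenone
Product: 18 (3R,3aR,7S,8aR)-6-(tert-butyldiphenylsilyloxymethyl)-7-hydroxy-8a-methyl-3-(propan-2-yl)-3-(triethylsilyloxy)-2,3,3a,7,8,8a-hexahydroazulen-4(1H)-one
Conditions: SmI2 (2.2 equiv), THF–MeOH (10:1), −78 °C
Reagents that add atoms: none
Why: Samarium(II) reduction of an α-alkoxy ketone, in which electron transfer to the C4 carbonyl expels the bridge oxygen from C3a with relief of bicyclic strain, methanol protonates the samarium enolate before it can lose the β-silyloxy group, and the proton should arrive anti to the quasi-axial 8a-methyl and the C3 silyl ether, on the face of the freed C7 alkoxide, giving the trans ring fusion that should also be the more stable one because it keeps C4 trans to the isopropyl group.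

Step 14
Reactants: 18 (3R,3aR,7S,8aR)-7-hydroxy enone
Product: 19 (3R,3aR,7S,8aR)-7-acetoxy-6-(tert-butyldiphenylsilyloxymethyl)-8a-methyl-3-(propan-2-yl)-3-(triethylsilyloxy)-2,3,3a,7,8,8a-hexahydroazulen-4(1H)-one
Conditions: Ac2O, pyridine, DMAP (cat.), CH2Cl2, 0 °C → rt
Reagents that add atoms: acetic anhydride, CC(=O)OC(C)=O
Why: DMAP-catalysed acetylation makes the C7 oxygen a far better leaving group than the primary silyloxy group on the other γ-carbon of the enone, so the second reduction becomes site-selective, and the weak base avoids isomerisation of the γ-hydroxy enone.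

Step 15
Reactants: 19 (3R,3aR,7S,8aR)-7-acetoxy enone TES ether
Product: 20 (3R,3aR,7S,8aR)-7-acetoxy-6-(tert-butyldiphenylsilyloxymethyl)-3-hydroxy-8a-methyl-3-(propan-2-yl)-2,3,3a,7,8,8a-hexahydroazulen-4(1H)-one
Conditions: HF·pyridine, pyridine, THF, 0 °C
Reagents that add atoms: none
Why: Buffered fluoride desilylation cleaves the TES ether much faster than the primary TBDPS ether, and it is done at the conjugated enone stage, where no alkene can migrate and the mildly acidic medium permits neither retro-aldol cleavage nor dehydration.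

Step 16
Reactants: 20 (3R,3aR,7S,8aR)-7-acetoxy-3-hydroxy enone
Product: 21 (3R,3aR,8aR)-6-(tert-butyldiphenylsilyloxymethyl)-3-hydroxy-8a-methyl-3-(propan-2-yl)-2,3,3a,5,8,8a-hexahydroazulen-4(1H)-one
Conditions: SmI2 (2.2 equiv), THF–MeOH (10:1), −78 °C; pH 7 buffer; crude 21 used at once
Reagents that add atoms: none
Why: Vinylogous samarium(II) reduction of a γ-acyloxy enone, in which two electrons expel acetate from C7 to give the C4–C5–C6–C7 dienolate, kinetic protonation at the α-carbon C5 leaves the alkene at C6=C7 out of conjugation, and the C7 stereocentre is deleted.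

Step 17
Reactants: 21 (3R,3aR,8aR)-β,γ-unsaturated β'-hydroxy ketone
Product: 22 (3R,3aS,4S,8aR)-6-(tert-butyldiphenylsilyloxymethyl)-8a-methyl-3-(propan-2-yl)-1,2,3,3a,4,5,8,8a-octahydroazulene-3,4-diol
Conditions: Me4NBH(OAc)3, MeCN–AcOH (1:1), −25 °C
Reagents that add atoms: none
Why: Evans–Saksena hydroxyl-directed reduction, in which the C3 hydroxyl binds boron and delivers hydride to C4 from the face that carries the C3 oxygen and the 8a-methyl (the face an external hydride would avoid), so the new hydroxyl is anti to the C3 hydroxyl and cis to H3a (4S), while the acidic medium does not enolise the β,γ-unsaturated ketone.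

Step 18
Reactants: 23 4-hydroxybenzoic acid
Product: 25 4-(tert-butyldimethylsilyloxy)benzoic acid, via bis-silylated acid 24 (not isolated)
Conditions: TBSCl (2.2 equiv), imidazole, DMF, rt; then AcOH–THF–H2O, rt
Reagents that add atoms: tert-butyl(chloro)dimethylsilane, CC(C)(C)[Si](C)(C)Cl
Why: Silylation of both acidic hydroxyls followed by selective hydrolysis of the much more labile silyl ester, which leaves the aryl silyl ether in place.

Step 19
Reactants: 22 (3R,3aS,4S,8aR)-3,4-diol; 25 4-(tert-butyldimethylsilyloxy)benzoic acid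
Product: 26 (3R,3aS,4S,8aR)-6-(tert-butyldiphenylsilyloxymethyl)-3-hydroxy-8a-methyl-3-(propan-2-yl)-1,2,3,3a,4,5,8,8a-octahydroazulen-4-yl 4-(tert-butyldimethylsilyloxy)benzoate
Conditions: DCC, DMAP, CH2Cl2, rt
Reagents that add atoms: none
Why: Steglich esterification acylates only the secondary C4 hydroxyl, because the C3 hydroxyl is tertiary and flanked by isopropyl, and C4 keeps its configuration since its C–O bond is not broken.

Step 20
Reactants: 26 bis-silylated ester
Product: 27 (3R,3aS,4S,8aR)-3-hydroxy-6-(hydroxymethyl)-8a-methyl-3-(propan-2-yl)-1,2,3,3a,4,5,8,8a-octahydroazulen-4-yl 4-hydroxybenzoate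
Conditions: TBAF, AcOH (1:1), THF, 0 °C → rt
Reagents that add atoms: none
Why: Fluoride desilylation of both silyl ethers, buffered with acetic acid so that no free phenoxide or alkoxide can attack or transfer the benzoate.

Step 21
Reactants: 27 allylic alcohol
Product: 28 (3R,3aS,4S,8aR)-6-formyl-3-hydroxy-8a-methyl-3-(propan-2-yl)-1,2,3,3a,4,5,8,8a-octahydroazulen-4-yl 4-hydroxybenzoate
Conditions: activated MnO2, CH2Cl2, rt
Reagents that add atoms: none
Why: Manganese dioxide oxidation is selective for the primary allylic alcohol, the tertiary alcohol cannot be oxidised, the ester-deactivated phenol should be inert, and the neutral conditions leave the C6=C7 alkene and the homoallylic ester in place.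

Compound list
1 | 3-methylbutanal | CC(C)CC=O | starting material
2 | 3-methyl-2-methylidenebutanal | CC(C)C(=C)C=O | intermediate
3 | 3-methyl-2-methylidenebutan-1-ol | CC(C)C(=C)CO | intermediate
4 | (R)-[2-(propan-2-yl)oxiran-2-yl]methanol | CC(C)[C@@]1(CO)CO1 | intermediate
5 | (2-methylprop-2-en-1-yl)magnesium chloride | CC(=C)C[Mg]Cl | starting material
6 | (2R)-5-methyl-2-(propan-2-yl)hex-5-ene-1,2-diol | CC(C)[C@](O)(CCC(C)=C)CO | intermediate
7 | (2R)-5-methyl-2-(propan-2-yl)-1,2-bis(triethylsilyloxy)hex-5-ene | CC(C)[C@](O[Si](CC)(CC)CC)(CCC(C)=C)CO[Si](CC)(CC)CC | intermediate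
8 | (2R)-5-methyl-2-(propan-2-yl)-2-(triethylsilyloxy)hex-5-enal | CC(C)[C@](O[Si](CC)(CC)CC)(CCC(C)=C)C=O | intermediate
9 | methyl 5-bromofuran-3-carboxylate | COC(=O)c1coc(Br)c1 | starting material
10 | (5-bromofuran-3-yl)methanol | OCc1coc(Br)c1 | intermediate
11 | [(5-bromofuran-3-yl)methoxy](tert-butyl)diphenylsilane | CC(C)(C)[Si](OCc1coc(Br)c1)(c1ccccc1)c1ccccc1 | intermediate
12 | [4-(tert-butyldiphenylsilyloxymethyl)furan-2-yl]lithium (not isolated) | [Li]c1cc(CO[Si](c2ccccc2)(c2ccccc2)C(C)(C)C)co1 | intermediate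
13 | (2R)-1-[4-(tert-butyldiphenylsilyloxymethyl)furan-2-yl]-5-methyl-2-(propan-2-yl)-2-(triethylsilyloxy)hex-5-en-1-ol, C1 epimers | CC(C)[C@](O[Si](CC)(CC)CC)(CCC(C)=C)C(O)c1cc(CO[Si](c2ccccc2)(c2ccccc2)C(C)(C)C)co1 | intermediate
14 | 5-(tert-butyldiphenylsilyloxymethyl)-2-[(3R)-2,6-dimethyl-3-(triethylsilyloxy)hept-6-en-3-yl]-6-hydroxy-2H-pyran-3(6H)-one, C2/C6 epimers | CC(C)[C@](O[Si](CC)(CC)CC)(CCC(C)=C)C1OC(O)C(CO[Si](c2ccccc2)(c2ccccc2)C(C)(C)C)=CC1=O | intermediate
15 | 6-acetoxy derivative of 14 (key-step precursor), C2/C6 epimers | CC(C)[C@](O[Si](CC)(CC)CC)(CCC(C)=C)C1OC(OC(C)=O)C(CO[Si](c2ccccc2)(c2ccccc2)C(C)(C)C)=CC1=O | intermediate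
16 | 5-(tert-butyldiphenylsilyloxymethyl)-2-[(3R)-2,6-dimethyl-3-(triethylsilyloxy)hept-6-en-3-yl]pyrylium-3-olate (not isolated) | CC(C)[C@](O[Si](CC)(CC)CC)(CCC(C)=C)c1[o+]cc(CO[Si](c2ccccc2)(c2ccccc2)C(C)(C)C)cc1[O-] | intermediate
17 | (3R,3aS,7S,8aR)-6-(tert-butyldiphenylsilyloxymethyl)-8a-methyl-3-(propan-2-yl)-3-(triethylsilyloxy)-1,2,3,7,8,8a-hexahydro-4H-3a,7-epoxyazulen-4-one | CC(C)[C@]1(O[Si](CC)(CC)CC)CC[C@]2(C)C[C@H]3C(CO[Si](c4ccccc4)(c4ccccc4)C(C)(C)C)=CC(=O)[C@]21O3 | intermediate
18 | (3R,3aR,7S,8aR)-6-(tert-butyldiphenylsilyloxymethyl)-7-hydroxy-8a-methyl-3-(propan-2-yl)-3-(triethylsilyloxy)-2,3,3a,7,8,8a-hexahydroazulen-4(1H)-one | CC(C)[C@]1(O[Si](CC)(CC)CC)CC[C@]2(C)C[C@H](O)C(CO[Si](c3ccccc3)(c3ccccc3)C(C)(C)C)=CC(=O)[C@H]21 | intermediate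
19 | (3R,3aR,7S,8aR)-7-acetoxy-6-(tert-butyldiphenylsilyloxymethyl)-8a-methyl-3-(propan-2-yl)-3-(triethylsilyloxy)-2,3,3a,7,8,8a-hexahydroazulen-4(1H)-one | CC(C)[C@]1(O[Si](CC)(CC)CC)CC[C@]2(C)C[C@H](OC(C)=O)C(CO[Si](c3ccccc3)(c3ccccc3)C(C)(C)C)=CC(=O)[C@H]21 | intermediate
20 | (3R,3aR,7S,8aR)-7-acetoxy-6-(tert-butyldiphenylsilyloxymethyl)-3-hydroxy-8a-methyl-3-(propan-2-yl)-2,3,3a,7,8,8a-hexahydroazulen-4(1H)-one | CC(C)[C@]1(O)CC[C@]2(C)C[C@H](OC(C)=O)C(CO[Si](c3ccccc3)(c3ccccc3)C(C)(C)C)=CC(=O)[C@H]21 | intermediate
21 | (3R,3aR,8aR)-6-(tert-butyldiphenylsilyloxymethyl)-3-hydroxy-8a-methyl-3-(propan-2-yl)-2,3,3a,5,8,8a-hexahydroazulen-4(1H)-one | CC(C)[C@]1(O)CC[C@]2(C)CC=C(CO[Si](c3ccccc3)(c3ccccc3)C(C)(C)C)CC(=O)[C@H]21 | intermediate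
22 | (3R,3aS,4S,8aR)-6-(tert-butyldiphenylsilyloxymethyl)-8a-methyl-3-(propan-2-yl)-1,2,3,3a,4,5,8,8a-octahydroazulene-3,4-diol | CC(C)[C@]1(O)CC[C@]2(C)CC=C(CO[Si](c3ccccc3)(c3ccccc3)C(C)(C)C)C[C@H](O)[C@H]21 | intermediate
23 | 4-hydroxybenzoic acid | OC(=O)c1ccc(O)cc1 | starting material
24 | tert-butyldimethylsilyl 4-(tert-butyldimethylsilyloxy)benzoate (not isolated) | CC(C)(C)[Si](C)(C)OC(=O)c1ccc(O[Si](C)(C)C(C)(C)C)cc1 | intermediate
25 | 4-(tert-butyldimethylsilyloxy)benzoic acid | CC(C)(C)[Si](C)(C)Oc1ccc(cc1)C(=O)O | intermediate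
26 | (3R,3aS,4S,8aR)-6-(tert-butyldiphenylsilyloxymethyl)-3-hydroxy-8a-methyl-3-(propan-2-yl)-1,2,3,3a,4,5,8,8a-octahydroazulen-4-yl 4-(tert-butyldimethylsilyloxy)benzoate | CC(C)[C@]1(O)CC[C@]2(C)CC=C(CO[Si](c3ccccc3)(c3ccccc3)C(C)(C)C)C[C@H](OC(=O)c3ccc(O[Si](C)(C)C(C)(C)C)cc3)[C@H]21 | intermediate
27 | (3R,3aS,4S,8aR)-3-hydroxy-6-(hydroxymethyl)-8a-methyl-3-(propan-2-yl)-1,2,3,3a,4,5,8,8a-octahydroazulen-4-yl 4-hydroxybenzoate | CC(C)[C@]1(O)CC[C@]2(C)CC=C(CO)C[C@H](OC(=O)c3ccc(O)cc3)[C@H]21 | intermediate
28 | (3R,3aS,4S,8aR)-6-formyl-3-hydroxy-8a-methyl-3-(propan-2-yl)-1,2,3,3a,4,5,8,8a-octahydroazulen-4-yl 4-hydroxybenzoate | CC(C)[C@]1(O)CC[C@]2(C)CC=C(C=O)C[C@H](OC(=O)c3ccc(O)cc3)[C@H]21 | target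

Total step count: 21 (18 in the main line, 2 for the furan, 1 for the acid).
Longest linear sequence: 18 steps, from 1 to 28 (steps 1–6, 9–17 and 19–21).

Steps most likely to fail

Step 12.
- **What may go wrong:** Bond formation between the hindered ylide terminus C3a and the disubstituted alkene carbon creates three contiguous fully substituted carbons. It may be slow enough for the ylide to be lost by dimerisation. The C3 centre alone may also discriminate poorly between the two ylide faces.
- **Fallback:** It replaces substrate control by catalyst control, sets out from 14 and comes back at 17. Lactol 14 is acylated with 4-(methylsulfanyl)benzoyl chloride (Et3N, DMAP, CH2Cl2) to the pyranone 4-(methylsulfanyl)benzoate F1. F1 is then treated with a chiral primary-amine thiourea, an achiral N,N'-diaryl thiourea and acetic acid in toluene at 40 °C. This is the known dual-catalytic intramolecular (5+2) process. The amine condenses with the C4 ketone and the thioureas abstract the aroate by anion binding. The resulting cationic aminopyrylium is more reactive than the neutral ylide and is shielded on one face by the catalyst. It adds to the alkene, and hydrolysis of the enamine returns 17. The catalyst enantiomer that reinforces the bias of C3 is used.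

Step 13.
- **What may go wrong:** Electron transfer to the bridged enone may take other courses. These are cleavage at C7–O, loss of the allylic silyloxy group, 1,4-reduction and reductive dimerisation. The enolate may also expel silanolate or be protonated on the wrong face.
- **Fallback:** It removes the enone before the bridge is opened and rebuilds the alkene by dehydration. It sets out from 17 and comes back at 21. Hydrogenation of 17 (H2, Pd/C, EtOAc) should occur from the face of the oxygen bridge, since the endo 8a-methyl blocks the other, and gives the saturated bridged ketone F2. As a plain α-alkoxy ketone, F2 has only one bond to lose on SmI2 reduction (THF–MeOH), which gives the 7-hydroxy ketone F3. H6 and the C7 hydroxyl are cis in F3, so syn-elimination with the Burgess reagent (toluene, 50 °C) can form the trisubstituted C6=C7 alkene of the TES-protected β,γ-unsaturated ketone F4. HF·pyridine then gives 21.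

Step 16.
- **What may go wrong:** The dienolate may be protonated at C7, or the alkene may slide back into conjugation during quench and work-up. The chelated ketone may also be reduced further.
- **Fallback:** It avoids any dienolate, sets out from 18 and comes back at 21. Compound 18 is desilylated (HF·pyridine, THF) to the 3,7-dihydroxy enone F5. Mitsunobu displacement of the secondary allylic C7 hydroxyl with 2-nitrobenzenesulfonylhydrazide (PPh3, DEAD, THF, −30 °C) leaves the tertiary hydroxyl alone and gives the N-allyl sulfonylhydrazine F6. On warming, F6 loses the sulfinic acid to give the allylic diazene F7. Retro-ene loss of nitrogen from F7 carries hydrogen to C5 and moves the alkene to C6=C7. This reductive allylic transposition gives 21 under neutral conditions.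

Further compounds
F1 | step 12 | 5-(tert-butyldiphenylsilyloxymethyl)-2-[(3R)-2,6-dimethyl-3-(triethylsilyloxy)hept-6-en-3-yl]-3-oxo-3,6-dihydro-2H-pyran-6-yl 4-(methylsulfanyl)benzoate | CC(C)[C@](O[Si](CC)(CC)CC)(CCC(C)=C)C1OC(OC(=O)c2ccc(SC)cc2)C(CO[Si](c2ccccc2)(c2ccccc2)C(C)(C)C)=CC1=O
F2 | step 13 | (3R,3aS,6R,7S,8aR)-6-(tert-butyldiphenylsilyloxymethyl)-8a-methyl-3-(propan-2-yl)-3-(triethylsilyloxy)octahydro-4H-3a,7-epoxyazulen-4-one | CC(C)[C@]1(O[Si](CC)(CC)CC)CC[C@]2(C)C[C@H]3[C@@H](CO[Si](c4ccccc4)(c4ccccc4)C(C)(C)C)CC(=O)[C@]21O3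
F3 | step 13 | 6-(tert-butyldiphenylsilyloxymethyl)-7-hydroxy-8a-methyl-3-(propan-2-yl)-3-(triethylsilyloxy)octahydroazulen-4(1H)-one with H3a, H6 and the 7-OH on one face | CC(C)[C@]1(O[Si](CC)(CC)CC)CC[C@]2(C)C[C@H](O)[C@@H](CO[Si](c3ccccc3)(c3ccccc3)C(C)(C)C)CC(=O)[C@H]21
F4 | step 13 | (3R,3aR,8aR)-6-(tert-butyldiphenylsilyloxymethyl)-8a-methyl-3-(propan-2-yl)-3-(triethylsilyloxy)-2,3,3a,5,8,8a-hexahydroazulen-4(1H)-one | CC(C)[C@]1(O[Si](CC)(CC)CC)CC[C@]2(C)CC=C(CO[Si](c3ccccc3)(c3ccccc3)C(C)(C)C)CC(=O)[C@H]21
F5 | step 16 | (3R,3aR,7S,8aR)-6-(tert-butyldiphenylsilyloxymethyl)-3,7-dihydroxy-8a-methyl-3-(propan-2-yl)-2,3,3a,7,8,8a-hexahydroazulen-4(1H)-one | CC(C)[C@]1(O)CC[C@]2(C)C[C@H](O)C(CO[Si](c3ccccc3)(c3ccccc3)C(C)(C)C)=CC(=O)[C@H]21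
F6 | step 16 | N-allyl-N-(2-nitrophenylsulfonyl)hydrazine from F5 with inverted C7 | CC(C)[C@]1(O)CC[C@]2(C)C[C@@H](N(N)S(=O)(=O)c3ccccc3[N+](=O)[O-])C(CO[Si](c3ccccc3)(c3ccccc3)C(C)(C)C)=CC(=O)[C@H]21
F7 | step 16 | allylic diazene at C7 | CC(C)[C@]1(O)CC[C@]2(C)C[C@@H](N=N)C(CO[Si](c3ccccc3)(c3ccccc3)C(C)(C)C)=CC(=O)[C@H]21
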